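The route rests on disconnecting C8–C8', the ring-fusion bond shared by both tetrahydrofuran rings of the 3,7-dioxabicyclo[3.3.0]octane core. The precursor is an acyclic ether: guaiacyl carbinol carbon C7 bears a C8–C9 oxirane and an O-sinapyl chain whose syringyl oxygen already carries the silyl-protected erythro glycerol unit. Cp2TiCl opens the oxirane to a C8 radical that closes ring A (O, C7, C8, C8', C9') onto the C8'=C7' alkene; iodine then lets the freed C9 oxygen close ring B (O, C9, C8, C8', C7') at benzylic C7'. One operation forms the bond, both rings and three stereocentres from C7 alone, exploiting that C8 and C8' each lie between a benzylic carbon and an oxygen-bearing methylene.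

Key step: step 14

Remark: lignan numbering is used (C7–C9 guaiacyl half, C7'–C9' syringyl half, C7''–C9'' glycerol chain); methyl sinapate 6 and the chloroacetyl imide 7 are taken as purchasable.

Step 1
Reactants: 1 vanillin
Product: 2 TIPS-vanillin
Conditions: TIPSCl, imidazole, DMF, rt
Reagents that add atoms: triisopropylsilyl chloride, CC(C)[Si](Cl)(C(C)C)C(C)C
Why: Imidazole-promoted O-silylation of the phenol; the bulky aryl TIPS ether should tolerate the Grignard, alkoxide, boron and titanium chemistry ahead and falls to fluoride at the end.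

Step 2
Reactants: 2 TIPS-vanillin; 3 vinylmagnesium bromide
Product: 4 racemic aryl vinyl carbinol
Conditions: THF, −78 → 0 °C; aq NH4Cl
Reagents that add atoms: none
Why: Grignard 1,2-addition to the aryl aldehyde should give the racemic allylic alcohol whose carbinol carbon becomes C7.

Step 3
Reactants: 4 racemic aryl vinyl carbinol
Product: 5 erythro epoxy alcohol
Conditions: Ti(OiPr)4 (0.2 equiv), D-(−)-diisopropyl tartrate (0.24 equiv), tBuOOH (0.5 equiv), 4 Å sieves, CH2Cl2, −20 °C
Reagents that add atoms: tert-butyl hydroperoxide, CC(C)(C)OO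
Why: Sharpless kinetic resolution, in which the D-(−)-tartrate catalyst should epoxidise the (S)-enantiomer of 4 much faster than the (R)-enantiomer (left behind as allylic alcohol) and give the erythro epoxy alcohol, so that C7 is fixed in the sense of 7S of the target (it reads R in 5 only because oxiranyl outranks aryl) and the oxirane centre is set by the same reagent-controlled face selection.

Step 4
Reactants: 6 methyl (E)-sinapate; 7 (S)-4-benzyl-3-(chloroacetyl)oxazolidin-2-one
Product: 8 aryloxyacetyl imide
Conditions: K2CO3, NaI (0.1 equiv), MeCN, 40 °C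
Reagents that add atoms: none
Why: Williamson O-alkylation of the hindered but nucleophilic 2,6-dimethoxyphenoxide by the activated α-halo imide under Finkelstein catalysis, with no stereocentre touched.

Step 5
Reactants: 8 aryloxyacetyl imide; 2 TIPS-vanillin
Product: 9 syn-aldol adduct
Conditions: Bu2BOTf, iPr2NEt, CH2Cl2, 0 °C; 2, −78 → 0 °C; pH 7 buffer, MeOH, H2O2
Reagents that add atoms: none
Why: Evans syn-aldol, in which the Z-boron enolate should add to the aldehyde through a closed chair transition state on the enolate face opposite the benzyl group of the (S)-auxiliary, setting C8'' in its final configuration and C7'' as the syn (threo) epimer that is inverted in step 8.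

Step 6
Reactants: 9 syn-aldol adduct
Product: 10 threo diol
Conditions: NaBH4, THF/H2O 4:1, 0 °C → rt
Reagents that add atoms: none
Why: NaBH4 in wet THF reductively cleaves N-acyl oxazolidinones to primary alcohols and should leave the conjugated methyl ester and both stereocentres untouched while releasing the auxiliary.

Step 7
Reactants: 10 threo diol
Product: 11 threo primary TBS ether
Conditions: TBSCl (1.05 equiv), imidazole, CH2Cl2, 0 °C
Reagents that add atoms: tert-butyldimethylsilyl chloride, CC(C)(C)[Si](C)(C)Cl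
Why: Silylation with one equivalent of TBSCl should be selective for the primary C9'' hydroxyl over the hindered secondary benzylic one.

Step 8
Reactants: 11 threo primary TBS ether
Product: 12 erythro 4-nitrobenzoate
Conditions: 4-O2NC6H4CO2H, PPh3, DIAD, toluene, 0 °C → rt
Reagents that add atoms: 4-nitrobenzoic acid, O=C(O)c1ccc(cc1)[N+](=O)[O-]
Why: Mitsunobu esterification should displace the activated C7'' oxygen by SN2 with inversion, turning the threo (7''R,8''R) into the erythro (7''S,8''R) series, the inductively withdrawing β-aryloxy group disfavouring benzylic ionisation.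

Step 9
Reactants: 12 erythro 4-nitrobenzoate
Product: 13 erythro alcohol
Conditions: K2CO3 (0.2 equiv), MeOH, 0 °C
Reagents that add atoms: none
Why: Mild transesterification removes the activated 4-nitrobenzoate without touching a stereocentre, and a possible 1,3-shift of the TBS group is harmless because the other hydroxyl receives the same group next.

Step 10
Reactants: 13 erythro alcohol
Product: 14 erythro bis-TBS ester
Conditions: TBSOTf, 2,6-lutidine, CH2Cl2, −78 → 0 °C
Reagents that add atoms: tert-butyldimethylsilyl triflate, CC(C)(C)[Si](C)(C)OS(=O)(=O)C(F)(F)F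
Why: Silyl triflate with a hindered base silylates the secondary benzylic alcohol, leaving a side chain that carries only fluoride-labile groups.

Step 11
Reactants: 14 erythro bis-TBS ester
Product: 15 allylic alcohol
Conditions: iBu2AlH (2.5 equiv), CH2Cl2, −78 °C; aq potassium sodium tartrate
Reagents that add atoms: none
Why: 1,2-Reduction of the cinnamate ester by iBu2AlH should give the (E)-allylic alcohol with all silyl ethers intact.

Step 12
Reactants: 15 allylic alcohol
Product: 16 allylic bromide
Conditions: CBr4, PPh3, CH2Cl2, −20 → 0 °C; used crude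
Reagents that add atoms: carbon tetrabromide, BrC(Br)(Br)Br
Why: Appel bromination under neutral conditions converts the primary allylic alcohol into the (E)-bromide without acid that would ionise the electron-rich cinnamyl system.

Step 13
Reactants: 5 erythro epoxy alcohol; 16 allylic bromide
Product: 17 epoxy sinapyl ether
Conditions: NaH, Bu4NI (0.1 equiv), THF/DMF 5:1, 0 °C → rt
Reagents that add atoms: none
Why: Williamson etherification (SN2, alkene geometry retained) forms the C7–O–C9' ether, and adding NaH to the mixture of both partners keeps the alkoxide concentration low and should suppress Payne rearrangement, C7 being untouched.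

Step 14
Reactants: 17 epoxy sinapyl ether
Product: 20 tetrasilyl hedyotol C, via benzylic titanium alkoxide 18 (not isolated), via benzylic iodide 19 (not isolated)
Conditions: Cp2TiCl (from Cp2TiCl2 and Zn dust, 2.5 equiv, slow addition), THF, rt; then I2 (1.3 equiv), rt → 45 °C
Reagents that add atoms: none
Why: Cp2TiCl (trivalent titanium) opens the terminal oxirane by single-electron transfer to the secondary C8 radical with the C9 oxygen bound to tetravalent titanium, the radical adds 5-exo-trig to C8' of the sinapyl alkene to form the C8–C8' bond and ring A (O, C7, C8, C8', C9'), and a second Cp2TiCl captures the benzylic C7' radical as 18. Iodine then cleaves the C7'–Ti bond to the benzylic iodide 19, which ionises at the electron-rich benzylic carbon and is captured by the C9 titanium alkoxide in a 5-exo-tet closure of ring B (O, C9, C8, C8', C7'). The closest known reaction type is the Cp2TiCl-mediated reductive epoxide opening with 5-exo radical cyclisation onto a cinnamyl ether followed by iodine-induced etherification, a radical–polar crossover established for 2,6-diaryl-3,7-dioxabicyclo[3.3.0]octanes. C8 should be set trans to the C7 aryl group, which sits pseudo-equatorial in the chair-like 5-exo transition state; C8' should be set cis to C8 by the usual 1,5-cis preference of a radical substituted at the attacking carbon, the only arrangement that can close the cis-fused bicycle; and C7' should place its aryl group exo on the convex face in the ionic closure. The step needs cyclisation to outrun capture of the C8 radical by a second Cp2TiCl (which would end in β-alkoxide elimination), and the fast styrene-type acceptor together with slow addition of the reagent should secure this. The oxirane configuration at C8 is erased in the radical, so C7 alone relays the absolute configuration to the three new stereocentres.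

Step 15
Reactants: 20 tetrasilyl hedyotol C
Product: 21 hedyotol C
Conditions: Bu4NF, AcOH, THF, 0 °C → rt
Reagents that add atoms: none
Why: Fluoride cleaves the two aryl TIPS and the two alkyl TBS ethers in one operation, acetic acid buffering the phenoxides so that neither the benzylic ethers of the core nor the 4-hydroxybenzylic alcohol should ionise, and no stereocentre is touched.

Compound list
1 | vanillin (4-hydroxy-3-methoxybenzaldehyde) | COc1cc(C=O)ccc1O | starting material
2 | TIPS-vanillin, 3-methoxy-4-(triisopropylsilyloxy)benzaldehyde | COc1cc(C=O)ccc1O[Si](C(C)C)(C(C)C)C(C)C | intermediate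
3 | vinylmagnesium bromide | C=C[Mg]Br | starting material
4 | rac-1-[3-methoxy-4-(triisopropylsilyloxy)phenyl]prop-2-en-1-ol | COc1cc(C(O)C=C)ccc1O[Si](C(C)C)(C(C)C)C(C)C | intermediate
5 | (R)-[3-methoxy-4-(triisopropylsilyloxy)phenyl][(2S)-oxiran-2-yl]methanol (erythro) | COc1cc([C@@H](O)[C@@H]2CO2)ccc1O[Si](C(C)C)(C(C)C)C(C)C | intermediate
6 | methyl (E)-sinapate, methyl (E)-3-(4-hydroxy-3,5-dimethoxyphenyl)acrylate | COC(=O)/C=C/c1cc(OC)c(O)c(OC)c1 | starting material
7 | (S)-4-benzyl-3-(chloroacetyl)oxazolidin-2-one | O=C(CCl)N1[C@@H](Cc2ccccc2)COC1=O | starting material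
8 | (S)-4-benzyl-3-{2-[2,6-dimethoxy-4-((E)-3-methoxy-3-oxoprop-1-enyl)phenoxy]acetyl}oxazolidin-2-one | COC(=O)/C=C/c1cc(OC)c(OCC(=O)N2[C@@H](Cc3ccccc3)COC2=O)c(OC)c1 | intermediate
9 | (S)-4-benzyl-3-[(2S,3R)-2-{2,6-dimethoxy-4-[(E)-3-methoxy-3-oxoprop-1-enyl]phenoxy}-3-hydroxy-3-(3-methoxy-4-triisopropylsilyloxyphenyl)propanoyl]oxazolidin-2-one (syn aldol) | COC(=O)/C=C/c1cc(OC)c(O[C@H](C(=O)N2[C@@H](Cc3ccccc3)COC2=O)[C@H](O)c2ccc(O[Si](C(C)C)(C(C)C)C(C)C)c(OC)c2)c(OC)c1 | intermediate
10 | methyl (E)-3-{4-[(1R,2R)-1,3-dihydroxy-1-(3-methoxy-4-triisopropylsilyloxyphenyl)propan-2-yloxy]-3,5-dimethoxyphenyl}acrylate (threo diol) | COC(=O)/C=C/c1cc(OC)c(O[C@H](CO)[C@H](O)c2ccc(O[Si](C(C)C)(C(C)C)C(C)C)c(OC)c2)c(OC)c1 | intermediate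
11 | threo (1R,2R) alcohol, as 10 with the primary C9'' hydroxyl as tert-butyldimethylsilyl ether | COC(=O)/C=C/c1cc(OC)c(O[C@H](CO[Si](C)(C)C(C)(C)C)[C@H](O)c2ccc(O[Si](C(C)C)(C(C)C)C(C)C)c(OC)c2)c(OC)c1 | intermediate
12 | erythro (1S,2R) 4-nitrobenzoate, C7'' esterified with inversion, C9'' as TBS ether | COC(=O)/C=C/c1cc(OC)c(O[C@H](CO[Si](C)(C)C(C)(C)C)[C@@H](OC(=O)c2ccc(cc2)[N+](=O)[O-])c2ccc(O[Si](C(C)C)(C(C)C)C(C)C)c(OC)c2)c(OC)c1 | intermediate
13 | erythro (1S,2R) alcohol, C7'' hydroxyl free, C9'' as TBS ether | COC(=O)/C=C/c1cc(OC)c(O[C@H](CO[Si](C)(C)C(C)(C)C)[C@@H](O)c2ccc(O[Si](C(C)C)(C(C)C)C(C)C)c(OC)c2)c(OC)c1 | intermediate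
14 | methyl (E)-3-{4-[(1S,2R)-1,3-bis(tert-butyldimethylsilyloxy)-1-(3-methoxy-4-triisopropylsilyloxyphenyl)propan-2-yloxy]-3,5-dimethoxyphenyl}acrylate | COC(=O)/C=C/c1cc(OC)c(O[C@H](CO[Si](C)(C)C(C)(C)C)[C@@H](O[Si](C)(C)C(C)(C)C)c2ccc(O[Si](C(C)C)(C(C)C)C(C)C)c(OC)c2)c(OC)c1 | intermediate
15 | (E)-allylic alcohol, as 14 with CH2OH in place of CO2Me | OC/C=C/c1cc(OC)c(O[C@H](CO[Si](C)(C)C(C)(C)C)[C@@H](O[Si](C)(C)C(C)(C)C)c2ccc(O[Si](C(C)C)(C(C)C)C(C)C)c(OC)c2)c(OC)c1 | intermediate
16 | (E)-allylic bromide, as 15 with CH2Br | BrC/C=C/c1cc(OC)c(O[C@H](CO[Si](C)(C)C(C)(C)C)[C@@H](O[Si](C)(C)C(C)(C)C)c2ccc(O[Si](C(C)C)(C(C)C)C(C)C)c(OC)c2)c(OC)c1 | intermediate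
17 | epoxy ether: the (R)-carbinol oxygen of 5 carries the (E)-sinapyl chain of 16, (2S)-oxirane retained | COc1cc([C@@H](OC/C=C/c2cc(OC)c(O[C@H](CO[Si](C)(C)C(C)(C)C)[C@@H](O[Si](C)(C)C(C)(C)C)c3ccc(O[Si](C(C)C)(C(C)C)C(C)C)c(OC)c3)c(OC)c2)[C@@H]2CO2)ccc1O[Si](C(C)C)(C(C)C)C(C)C | intermediate
18 | (7S,8R,8'R) monocyclic tetrahydrofuran with C7'–TiCp2Cl and C9–O–TiCp2Cl, C7' undefined (each cyclopentadienyl drawn as a ring bonded through one carbon) | COc1cc([C@H]2OC[C@H](C([Ti](Cl)(C3C=CC=C3)C3C=CC=C3)c3cc(OC)c(O[C@H](CO[Si](C)(C)C(C)(C)C)[C@@H](O[Si](C)(C)C(C)(C)C)c4ccc(O[Si](C(C)C)(C(C)C)C(C)C)c(OC)c4)c(OC)c3)[C@@H]2CO[Ti](Cl)(C2C=CC=C2)C2C=CC=C2)ccc1O[Si](C(C)C)(C(C)C)C(C)C | intermediate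
19 | (7S,8R,8'R) monocyclic tetrahydrofuran with C7'–I and C9–O–TiCp2Cl, C7' undefined | COc1cc([C@H]2OC[C@H](C(I)c3cc(OC)c(O[C@H](CO[Si](C)(C)C(C)(C)C)[C@@H](O[Si](C)(C)C(C)(C)C)c4ccc(O[Si](C(C)C)(C(C)C)C(C)C)c(OC)c4)c(OC)c3)[C@@H]2CO[Ti](Cl)(C2C=CC=C2)C2C=CC=C2)ccc1O[Si](C(C)C)(C(C)C)C(C)C | intermediate
20 | tetrasilyl hedyotol C: (7S,8R,7'S,8'R) furofuran, both phenols as TIPS ethers, C7''–O and C9''–O as TBS ethers, (7''S,8''R) | COc1cc([C@H]2OC[C@H]3[C@@H]2CO[C@@H]3c2cc(OC)c(O[C@H](CO[Si](C)(C)C(C)(C)C)[C@@H](O[Si](C)(C)C(C)(C)C)c3ccc(O[Si](C(C)C)(C(C)C)C(C)C)c(OC)c3)c(OC)c2)ccc1O[Si](C(C)C)(C(C)C)C(C)C | intermediate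
21 | hedyotol C | COc1cc([C@H]2OC[C@H]3[C@@H]2CO[C@@H]3c2cc(OC)c(O[C@H](CO)[C@@H](O)c3ccc(O)c(OC)c3)c(OC)c2)ccc1O | target

Total step count: 15. Longest linear sequence: 12 steps (steps 4–15, from methyl sinapate).

Steps most likely to fail

Step 14. The benzylic carbon–titanium bond of 18 may be lost to protonation before iodination, or the ionic closure may be unselective, so that ring B does not form cleanly. The fallback sets out from 17 and returns at 20. 17 is cyclised with Cp2TiCl alone and quenched with aqueous NaH2PO4, so that the benzylic titanium species is protonated on purpose and the (7S,8R,8'R) monocyclic 7'-deoxy tetrahydrofuran alcohol F1 is isolated. Ring B is then closed in a separate Suárez hypoiodite reaction (PhI(OAc)2, I2, cyclohexane/CH2Cl2, visible light): the C9 alkoxy radical abstracts a benzylic hydrogen from C7' by 1,5-hydrogen transfer, and the benzylic iodide so formed is displaced by the C9 oxygen.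

Step 8. The activated, electron-rich benzylic oxygen may ionise (partial retention or elimination) instead of undergoing clean SN2 inversion. The fallback sets out from 11 and returns at 13, bypassing 12. Dess–Martin periodinane (NaHCO3-buffered, CH2Cl2) oxidises 11 to the aryl ketone F2. Zn(BH4)2 in Et2O at −30 °C then reduces it under chelation control, zinc bridging the carbonyl and the C8'' aryloxy oxygen and hydride arriving from the face of the C8'' hydrogen, which should give the erythro alcohol.

Step 13. Payne rearrangement of the epoxy alkoxide and solvolytic decomposition of the allylic bromide may compete with O-alkylation. The fallback sets out from 15 (in place of 16) and returns at 17. 15 is acetylated (Ac2O, pyridine) to the sinapyl acetate F3. 5 is then allylated through its zinc alkoxide under palladium catalysis (Et2Zn 0.5 equiv, Pd(OAc)2, 2-(di-tert-butylphosphino)biphenyl, THF, rt); attack at the terminal carbon of the π-allyl complex should give the linear (E)-ether without strong base or a free allylic bromide.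

Further compounds
F1 | step 14 | (7S,8R,8'R) 7'-deoxy monocyclic tetrahydrofuran alcohol: 2-aryl-3-hydroxymethyl-4-benzyl tetrahydrofuran with C9–OH free, silyl groups as in 20 | COc1cc([C@H]2OC[C@H](Cc3cc(OC)c(O[C@H](CO[Si](C)(C)C(C)(C)C)[C@@H](O[Si](C)(C)C(C)(C)C)c4ccc(O[Si](C(C)C)(C(C)C)C(C)C)c(OC)c4)c(OC)c3)[C@@H]2CO)ccc1O[Si](C(C)C)(C(C)C)C(C)C
F2 | step 8 | methyl (E)-3-{4-[(2R)-3-(tert-butyldimethylsilyloxy)-1-(3-methoxy-4-triisopropylsilyloxyphenyl)-1-oxopropan-2-yloxy]-3,5-dimethoxyphenyl}acrylate | COC(=O)/C=C/c1cc(OC)c(O[C@H](CO[Si](C)(C)C(C)(C)C)C(=O)c2ccc(O[Si](C(C)C)(C(C)C)C(C)C)c(OC)c2)c(OC)c1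
F3 | step 13 | (E)-allylic acetate of 15 | CC(=O)OC/C=C/c1cc(OC)c(O[C@H](CO[Si](C)(C)C(C)(C)C)[C@@H](O[Si](C)(C)C(C)(C)C)c2ccc(O[Si](C(C)C)(C(C)C)C(C)C)c(OC)c2)c(OC)c1
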